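A flask in which target is merely made cannot hold less of it at 20.0 min than at 4.00 min, yet the alder run does. We have the flasks winter, autumn, dusk and spring to rank at 80 min, from two earlier runs at equal charges.

common to all: starting material 1.5 M; free catalyst 7.5 mM
- cedar: partner 1.5 M; temperature −10 °C; run made earlier
- alder: partner 1.5 M; temperature 20 °C; run made earlier
- winter: partner 3.00 M; temperature −5 °C; time 80 min
- autumn: partner 3.00 M; temperature 45 °C; time 80 min
- dusk: partner 3.00 M; temperature 20 °C; time 80 min
- spring: partner 3.00 M; at −5 °C until 1.0 h, from then on at 45 °C; time 80 min

| run | time / min | target / % |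
|---|---|---|
| cedar | 6.00 | 6 |
| cedar | 15.0 | 10 |
| cedar | 30.0 | 18 |
| cedar | 50.0 | 23 |
| cedar | 60.0 | 26 |
| alder | 2.00 | 15 |
| alder | 4.00 | 18 |
| alder | 8.00 | 16 |
| alder | 15.0 | 14 |
| alder | 20.0 | 10 |

(standard deviation of a reading: 1.5 percentage points)

* the best flask by amount of target, in percent of the starting material charged; "all alike" if 1.5 percentage points covers them all (winter / autumn / dusk / spring / all alike)
* amount of target at the end, in percent of the starting material charged, winter
* amount of target at the end, in percent of the starting material charged, autumn
* amount of target at the end, in percent of the starting material charged, dusk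
* amount of target at the end, in percent of the starting material charged, spring



Two readings seem not to go together. Over its first reading alder gained target 7.50 times as fast as cedar, 15% in 2.00 min against 6% in 6.00 min, yet alder's best reading, 18%, lies below cedar's last, 26%. The reckoning clears this up. Alder's best reading stands at 4.00 min, while cedar's readings still rise at 60.0 min, so as read from these runs the time of rising shrank by a factor of about 15.0, more than the speed gained.

Alder's fall gives us a clock for the flasks at its temperature: the halving time, the time in which target drops to a part in two if read as a plain decay. From 18% to 10% it is a reading of 18.9 min. Dusk, at the same temperature as alder, runs through 4.23 halving times.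

The readings do not say where the fall ends, so we set a scale. If doubled partner doubles the peak, dusk makes 36.0%. A decay to nothing leaves 1.91%, and the symmetric case, a reversible loss with even shares at rest, leaves 18.0%. We put dusk between these two and, with no fall in the readings of the cedar run, we too take winter as best.

The forecast gives winter as best, with winter 50% (38% to 62%), autumn 0.3% (0% to 2%), dusk 1.5% (0.3% to 5%) and spring 1.5% (0% to 8%). Of dusk it says: “peaks near 28%, then decays for over an hour to 1–2%”. Its dusk figure stands below our low end.

The flasks end at winter 35.2%, spring 27.3%, autumn 15.0% and dusk 9.84%, so winter is best.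

    catalyst intermediate B → free catalyst + target (k = 71.0 min⁻¹, Ea = 73.0 kJ mol⁻¹)
    partner + free catalyst ⇌ catalyst intermediate A (K = 0.220 M⁻¹, k = 59.0 M⁻¹ min⁻¹, Ea = 53.0 kJ mol⁻¹, ΔH = −14.0 kJ mol⁻¹)
    partner → decomposed reagent (k = 1.10 min⁻¹, Ea = 70.0 kJ mol⁻¹)
    target ⇌ isomer of the product (K = 2.20, k = 0.0320 min⁻¹, Ea = 82.0 kJ mol⁻¹, ΔH = −52.0 kJ mol⁻¹)
    free catalyst → spent catalyst (k = 0.0550 min⁻¹, Ea = 77.0 kJ mol⁻¹)
    starting material + catalyst intermediate A → catalyst intermediate B (k = 1400 M⁻¹ min⁻¹, Ea = 49.0 kJ mol⁻¹)
    (constants at 20 °C)

Dusk lies inside our scale: at its end it holds 9.84% of target beside 20.0% of isomer of the product, a target share of 33.0%. After those 4.23 halving times, dusk left ten times as long stands at 9.33%. The neighbouring flask with 0.030 M of free catalyst, at the temperature and time of dusk, has the same count of halving times and holds 26.0% of target beside 52.9% of isomer of the product, a target share of 33.0%.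

(The data come from a simulation on assumed constants, and the scatter is random.)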